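The trimer is cut at its two interflavan bonds, C4(top)–C6(middle) and C4(middle)–C8(bottom), into two epicatechin gallate units drawn from (−)-epicatechin and a catechin unit made de novo. The pyran ring of that catechin unit (O1, C2, C3, C4, C4a, C8a) is reached from a trans-2-aryl-3-(hydroxymethyl)-2,3-dihydrobenzofuran: on ionisation of the primary sulfonate the electron-rich ring A carbon C4a, flanked by O1 and the C5 and C7 oxygens, shifts from C3 to the exocyclic CH2 through a phenonium ion and water enters at C3 with inversion. One operation thus expands the furan ring to the pyran ring, forms C4–C4a and C3–O, and fixes the 2,3-trans relationship. The dihydrobenzofuran itself comes from an enantioselective rhodium carbenoid C–H insertion.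

Key step: step 6

Abbreviations in names: Bn = benzyl; DBB = 3,4-bis(benzyloxy)benzyl.

Assumption: the (R)-tert-leucinate catalyst Rh2(R-PTTL)4 is taken to deliver the (2S) series in step 4; if the sense of induction is the opposite, the (S)-tert-leucinate catalyst is used and nothing else changes.

**Route**

Step 1
Reactants: 1 phloroglucinol; 2 3,4-bis(benzyloxy)benzyl chloride
Product: 3 1,3,5-tris{[3,4-bis(benzyloxy)phenyl]methoxy}benzene
Conditions: 2 (3.3 equiv in all), K2CO3, DMF, 50 °C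
Reagents that add atoms: 3,4-bis(benzyloxy)benzyl chloride (the second and third equivalents of 2, one SMILES unit each), ClCc1ccc(OCc2ccccc2)c(OCc2ccccc2)c1.ClCc1ccc(OCc2ccccc2)c(OCc2ccccc2)c1
Why: Threefold Williamson ether synthesis in which one molecule of 1 takes up three molecules of 2 (carbonate in DMF favours O- over C-alkylation); the threefold-symmetric product makes every ring position and all three ArO–CH2 groups equivalent for steps 2 and 4.

Step 2
Reactants: 3 1,3,5-tris(DBB-oxy)benzene; 4 dimethyl oxalate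
Product: 5 methyl 2-oxo-2-[2,4,6-tris(DBB-oxy)phenyl]acetate
Conditions: n-BuLi, TMEDA, THF, 0 °C; then inverse addition to 4 (3 equiv), THF, −78 °C
Reagents that add atoms: none
Why: Directed ortho-metalation at a ring C–H flanked by two alkoxy groups, then acylation of the aryllithium by excess dimethyl oxalate, which should stop at the keto ester; no stereocentre is formed.

Step 3
Reactants: 5 methyl 2-oxo-2-[2,4,6-tris(DBB-oxy)phenyl]acetate
Product: 7 methyl 2-diazo-2-[2,4,6-tris(DBB-oxy)phenyl]acetate, via tosylhydrazone 6 (not isolated)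
Conditions: TsNHNH2, MeOH–CH2Cl2, 40 °C; then DBU, CH2Cl2, rt
Reagents that add atoms: p-toluenesulfonyl hydrazide, Cc1ccc(cc1)S(=O)(=O)NN
Why: Tosylhydrazone formation followed by base-induced loss of sulfinate (Bamford–Stevens-type diazo synthesis), the usual entry to aryldiazoacetates from aryl glyoxylates.

Step 4
Reactants: 7 methyl 2-diazo-2-[2,4,6-tris(DBB-oxy)phenyl]acetate
Product: 8 methyl (2S,3R)-2-[3,4-bis(benzyloxy)phenyl]-4,6-bis(DBB-oxy)-2,3-dihydro-1-benzofuran-3-carboxylate (cis)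
Conditions: Rh2(R-PTTL)4 (dirhodium tetrakis[N-phthaloyl-(R)-tert-leucinate], divalent rhodium, 2 mol %), toluene, −60 °C
Reagents that add atoms: none
Why: Intramolecular 1,5 C–H insertion of the donor/acceptor rhodium carbenoid into the electron-rich benzylic ether C–H closes the dihydrofuran ring; the two ortho ethers are equivalent, the concerted insertion gives the kinetic cis ester, and the chiral carboxylate ligands choose between the enantiotopic C–H bonds and so set C2 as S.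

Step 5
Reactants: 8 cis ester
Product: 10 {(2S,3R)-2-[3,4-bis(benzyloxy)phenyl]-4,6-bis(DBB-oxy)-2,3-dihydro-1-benzofuran-3-yl}methanol (trans), via trans ester 9 (not isolated)
Conditions: NaOMe (0.3 equiv), MeOH–THF, rt; then LiBH4, 0 °C → rt
Reagents that add atoms: none
Why: Methoxide epimerises the ester-bearing C3 to the thermodynamically preferred trans isomer without touching C2, and LiBH4 then reduces the ester to the primary alcohol (ester reduction).

Step 6
Reactants: 10 trans-2-aryl-3-(hydroxymethyl)dihydrobenzofuran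
Product: 13 (2R,3S)-2-[3,4-bis(benzyloxy)phenyl]-5,7-bis(DBB-oxy)-3,4-dihydro-2H-chromen-3-ol (protected (+)-catechin), via primary mesylate 11 (not isolated), via phenonium mesylate 12 (not isolated)
Conditions: Ms2O, 2,6-di-tert-butyl-4-methylpyridine, CH2Cl2, −20 °C; then (CF3)2CHOH–H2O (9:1), 0 °C → rt
Reagents that add atoms: water, O
Why: The primary mesylate ionises with anchimeric assistance of ring A (attack of C4a on the CH2 anti to the leaving group) to give the spiro-cyclopropyl arenium (phenonium) ion 12, whose charge is carried by O1 and the C5 and C7 oxygens; water then opens the three-membered ring at the ring-fusion carbon C3 anti to C4a, so that C4a has moved from C3 to the former CH2 (now C4). The closest known reaction type is the Wagner–Meerwein 1,2-aryl shift through phenonium ions in the solvolysis of 2-aryl-1-alkyl sulfonates, which gives 1-aryl-2-alkyl products, together with its ring-expanding variants (1-indanylmethyl to 2-tetralyl). The six-membered ring is not closed end to end: it results from 3-exo-tet closure of the cyclopropane followed by cleavage of its C3–C4a bond. C3 is the only stereocentre made and is set stereospecifically by inversion (backside attack of water against the departing aryl carbon), so the trans dihydrobenzofuran gives the 2,3-trans flavan-3-ol, and C2 is not touched. The step needs water to attack the secondary carbon C3 and not the CH2 of the bridged ion; an ionising, weakly nucleophilic medium (secondary over primary carbon) and formation of the unstrained chroman should favour this, and attack at CH2 only returns alcohol 10, which is recycled.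

Step 7
Reactants: 14 (−)-epicatechin
Product: 15 5,7,3',4'-tetra-O-benzyl-(−)-epicatechin
Conditions: BnBr (4.2 equiv), K2CO3, DMF, 0 °C → rt
Reagents that add atoms: benzyl bromide (four equivalents, one SMILES unit each), BrCc1ccccc1.BrCc1ccccc1.BrCc1ccccc1.BrCc1ccccc1
Why: Fourfold Williamson etherification of the four phenols; the secondary 3-OH is not deprotonated by carbonate and stays free.

Step 8
Reactants: 15 tetra-O-benzylepicatechin
Product: 16 8-bromo-5,7,3',4'-tetra-O-benzyl-(−)-epicatechin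
Conditions: NBS (1.0 equiv), CH2Cl2, −20 °C → rt
Reagents that add atoms: N-bromosuccinimide, O=C1CCC(=O)N1Br
Why: Electrophilic aromatic bromination; ring A is the most electron-rich ring and C8 is its preferred site.

Step 9
Reactants: 16 8-bromo-tetra-O-benzylepicatechin
Product: 17 8-bromo-5,7,3',4'-tetra-O-benzyl-4β-(2-ethoxyethoxy)-(−)-epicatechin (4-substituent trans to 3-OH)
Conditions: DDQ, 2-ethoxyethanol, CH2Cl2, rt
Reagents that add atoms: 2-ethoxyethanol, CCOCCO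
Why: DDQ benzylic oxidation: hydride abstraction from C4 gives the ring A-stabilised cation, which the alcohol traps on the β face, trans to the 3-OH and away from the 2-aryl group.

Step 10
Reactants: 17 4β-(2-ethoxyethoxy) alcohol; 18 3,4,5-tris(benzyloxy)benzoic acid
Product: 19 8-bromo-5,7,3',4'-tetra-O-benzyl-4β-(2-ethoxyethoxy)-(−)-epicatechin 3-O-[3,4,5-tris(benzyloxy)benzoate]
Conditions: DCC, DMAP, CH2Cl2, rt
Reagents that add atoms: none
Why: Steglich esterification of the secondary 3-OH.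

Step 11
Reactants: 19 8-bromo 4β-(2-ethoxyethoxy) gallate
Product: 20 6,8-dibromo-5,7,3',4'-tetra-O-benzyl-4β-(2-ethoxyethoxy)-(−)-epicatechin 3-O-[3,4,5-tris(benzyloxy)benzoate]
Conditions: NBS, CH2Cl2, 0 °C → rt, dark
Reagents that add atoms: N-bromosuccinimide, O=C1CCC(=O)N1Br
Why: Second electrophilic aromatic bromination at C6, the only ring A position left; the fully capped donor can no longer act as a nucleophile in step 13.

Step 12
Reactants: 19 8-bromo 4β-(2-ethoxyethoxy) gallate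
Product: 21 8-bromo-5,7,3',4'-tetra-O-benzyl-4β-(2,6-dimethylphenylsulfanyl)-(−)-epicatechin 3-O-[3,4,5-tris(benzyloxy)benzoate]
Conditions: 2,6-dimethylbenzenethiol (3 equiv), BF3·OEt2, CH2Cl2, −78 → −40 °C
Reagents that add atoms: 2,6-dimethylbenzenethiol, Cc1cccc(C)c1S
Why: Lewis acid-mediated SN1 exchange at C4: BF3·OEt2 ionises the 4-alkoxy group, the 3-O-galloyl group shields the α face (acyloxonium participation) and the thiol adds from the β face.

Step 13
Reactants: 20 dibromo donor; 21 thioether acceptor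
Product: 22 [6,8-dibromo-tetra-O-benzyl-3-O-(tri-O-benzylgalloyl)epicatechin]-(4β→6)-[8-bromo-tetra-O-benzyl-3-O-(tri-O-benzylgalloyl)-4β-(2,6-dimethylphenylsulfanyl)epicatechin]
Conditions: BF3·OEt2, 4 Å molecular sieves, CH2Cl2, −78 → −30 °C
Reagents that add atoms: none
Why: Friedel–Crafts alkylation by the flavan-4-yl cation: the hard Lewis acid ionises the 4-alkoxy group of 20 but should leave the hindered thioether of 21, C6 is the only free ring A position of 21, and neighbouring-group participation of the 3-O-galloyl group directs attack to the β face (3,4-trans).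

Step 14
Reactants: 22 dimeric thioether; 13 protected catechin (1.5 equiv)
Product: 23 protected trimer
Conditions: AgOTf, 2,6-di-tert-butyl-4-methylpyridine, 4 Å molecular sieves, CH2Cl2, −40 → 0 °C, dark
Reagents that add atoms: none
Why: Thiophilic silver activation of the 4-thioether gives the C4 cation, which alkylates 13 at C8 (Friedel–Crafts alkylation; C8 is the more reactive and less hindered free ring A position) from the β face through participation of the 3-O-galloyl group, while the hindered pyridine removes the acid that would endanger the DBB ethers.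

Step 15
Reactants: 23 protected trimer
Product: 24 target
Conditions: H2 (1 atm), Pd(OH)2/C, THF–MeOH–H2O, rt
Reagents that add atoms: none
Why: Catalytic hydrogenolysis cleaves all twenty benzyl ethers, the two ring A DBB ethers (as 4-methylcatechol) and the three aryl C–Br bonds; the esters, the interflavan bonds and all stereocentres are untouched.

**Compound list**

1 | phloroglucinol | Oc1cc(O)cc(O)c1 | starting material
2 | 3,4-bis(benzyloxy)benzyl chloride | ClCc1ccc(OCc2ccccc2)c(OCc2ccccc2)c1 | starting material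
3 | 1,3,5-tris{[3,4-bis(benzyloxy)phenyl]methoxy}benzene | c1c(OCc2ccc(OCc3ccccc3)c(OCc3ccccc3)c2)cc(OCc2ccc(OCc3ccccc3)c(OCc3ccccc3)c2)cc1OCc1ccc(OCc2ccccc2)c(OCc2ccccc2)c1 | intermediate
4 | dimethyl oxalate | COC(=O)C(=O)OC | starting material
5 | methyl 2-oxo-2-[2,4,6-tris(DBB-oxy)phenyl]acetate | COC(=O)C(=O)c1c(OCc2ccc(OCc3ccccc3)c(OCc3ccccc3)c2)cc(OCc2ccc(OCc3ccccc3)c(OCc3ccccc3)c2)cc1OCc1ccc(OCc2ccccc2)c(OCc2ccccc2)c1 | intermediate
6 | p-toluenesulfonylhydrazone of 5 | COC(=O)C(=NNS(=O)(=O)c1ccc(C)cc1)c1c(OCc2ccc(OCc3ccccc3)c(OCc3ccccc3)c2)cc(OCc2ccc(OCc3ccccc3)c(OCc3ccccc3)c2)cc1OCc1ccc(OCc2ccccc2)c(OCc2ccccc2)c1 | intermediate (not isolated)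
7 | methyl 2-diazo-2-[2,4,6-tris(DBB-oxy)phenyl]acetate | COC(=O)C(=[N+]=[N-])c1c(OCc2ccc(OCc3ccccc3)c(OCc3ccccc3)c2)cc(OCc2ccc(OCc3ccccc3)c(OCc3ccccc3)c2)cc1OCc1ccc(OCc2ccccc2)c(OCc2ccccc2)c1 | intermediate
8 | methyl (2S,3R)-2-[3,4-bis(benzyloxy)phenyl]-4,6-bis(DBB-oxy)-2,3-dihydro-1-benzofuran-3-carboxylate (cis) | COC(=O)[C@@H]1c2c(OCc3ccc(OCc4ccccc4)c(OCc4ccccc4)c3)cc(OCc3ccc(OCc4ccccc4)c(OCc4ccccc4)c3)cc2O[C@@H]1c1ccc(OCc2ccccc2)c(OCc2ccccc2)c1 | intermediate
9 | methyl (2S,3S)-2-[3,4-bis(benzyloxy)phenyl]-4,6-bis(DBB-oxy)-2,3-dihydro-1-benzofuran-3-carboxylate (trans) | COC(=O)[C@H]1c2c(OCc3ccc(OCc4ccccc4)c(OCc4ccccc4)c3)cc(OCc3ccc(OCc4ccccc4)c(OCc4ccccc4)c3)cc2O[C@@H]1c1ccc(OCc2ccccc2)c(OCc2ccccc2)c1 | intermediate (not isolated)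
10 | {(2S,3R)-2-[3,4-bis(benzyloxy)phenyl]-4,6-bis(DBB-oxy)-2,3-dihydro-1-benzofuran-3-yl}methanol (trans) | OC[C@H]1c2c(OCc3ccc(OCc4ccccc4)c(OCc4ccccc4)c3)cc(OCc3ccc(OCc4ccccc4)c(OCc4ccccc4)c3)cc2O[C@@H]1c1ccc(OCc2ccccc2)c(OCc2ccccc2)c1 | intermediate
11 | methanesulfonate of 10 | CS(=O)(=O)OC[C@H]1c2c(OCc3ccc(OCc4ccccc4)c(OCc4ccccc4)c3)cc(OCc3ccc(OCc4ccccc4)c(OCc4ccccc4)c3)cc2O[C@@H]1c1ccc(OCc2ccccc2)c(OCc2ccccc2)c1 | intermediate (not isolated)
12 | phenonium ion (cyclopropane spiro-fused at C4a and bridging C3 and the former CH2, on the face opposite the 2-aryl group) as its methanesulfonate | C1[C@@H]2[C@@H](c3ccc(OCc4ccccc4)c(OCc4ccccc4)c3)OC3=CC(=[O+]Cc4ccc(OCc5ccccc5)c(OCc5ccccc5)c4)C=C(OCc4ccc(OCc5ccccc5)c(OCc5ccccc5)c4)[C@@]123.CS(=O)(=O)[O-] | intermediate (not isolated)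
13 | (2R,3S)-2-[3,4-bis(benzyloxy)phenyl]-5,7-bis(DBB-oxy)-3,4-dihydro-2H-chromen-3-ol | O[C@H]1Cc2c(OCc3ccc(OCc4ccccc4)c(OCc4ccccc4)c3)cc(OCc3ccc(OCc4ccccc4)c(OCc4ccccc4)c3)cc2O[C@@H]1c1ccc(OCc2ccccc2)c(OCc2ccccc2)c1 | intermediate
14 | (−)-epicatechin, (2R,3R) | O[C@@H]1Cc2c(O)cc(O)cc2O[C@@H]1c1ccc(O)c(O)c1 | starting material
15 | 5,7,3',4'-tetra-O-benzyl-(−)-epicatechin | O[C@@H]1Cc2c(OCc3ccccc3)cc(OCc3ccccc3)cc2O[C@@H]1c1ccc(OCc2ccccc2)c(OCc2ccccc2)c1 | intermediate
16 | 8-bromo-5,7,3',4'-tetra-O-benzyl-(−)-epicatechin | O[C@@H]1Cc2c(OCc3ccccc3)cc(OCc3ccccc3)c(Br)c2O[C@@H]1c1ccc(OCc2ccccc2)c(OCc2ccccc2)c1 | intermediate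
17 | 8-bromo-5,7,3',4'-tetra-O-benzyl-4β-(2-ethoxyethoxy)-(−)-epicatechin | O[C@@H]1[C@@H](OCCOCC)c2c(OCc3ccccc3)cc(OCc3ccccc3)c(Br)c2O[C@@H]1c1ccc(OCc2ccccc2)c(OCc2ccccc2)c1 | intermediate
18 | 3,4,5-tris(benzyloxy)benzoic acid | OC(=O)c1cc(OCc2ccccc2)c(OCc2ccccc2)c(OCc2ccccc2)c1 | starting material
19 | 3-O-[3,4,5-tris(benzyloxy)benzoyl] ester of 17 | O=C(O[C@@H]1[C@@H](OCCOCC)c2c(OCc3ccccc3)cc(OCc3ccccc3)c(Br)c2O[C@@H]1c1ccc(OCc2ccccc2)c(OCc2ccccc2)c1)c1cc(OCc2ccccc2)c(OCc2ccccc2)c(OCc2ccccc2)c1 | intermediate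
20 | 6,8-dibromo analogue of 19 | O=C(O[C@@H]1[C@@H](OCCOCC)c2c(OCc3ccccc3)c(Br)c(OCc3ccccc3)c(Br)c2O[C@@H]1c1ccc(OCc2ccccc2)c(OCc2ccccc2)c1)c1cc(OCc2ccccc2)c(OCc2ccccc2)c(OCc2ccccc2)c1 | intermediate
21 | 4β-(2,6-dimethylphenylsulfanyl) analogue of 19 | O=C(O[C@@H]1[C@@H](Sc2c(C)cccc2C)c2c(OCc3ccccc3)cc(OCc3ccccc3)c(Br)c2O[C@@H]1c1ccc(OCc2ccccc2)c(OCc2ccccc2)c1)c1cc(OCc2ccccc2)c(OCc2ccccc2)c(OCc2ccccc2)c1 | intermediate
22 | (4β→6)-linked dimer, top unit 6,8-dibromo, lower unit 8-bromo with 4β-arylsulfanyl, both 3-O-(tri-O-benzylgalloyl) | O=C(O[C@@H]1[C@@H](c2c(OCc4ccccc4)c(Br)c3c(c2OCc2ccccc2)[C@H](Sc2c(C)cccc2C)[C@@H](OC(=O)c2cc(OCc4ccccc4)c(OCc4ccccc4)c(OCc4ccccc4)c2)[C@@H](c2ccc(OCc4ccccc4)c(OCc4ccccc4)c2)O3)c2c(OCc3ccccc3)c(Br)c(OCc3ccccc3)c(Br)c2O[C@@H]1c1ccc(OCc2ccccc2)c(OCc2ccccc2)c1)c1cc(OCc2ccccc2)c(OCc2ccccc2)c(OCc2ccccc2)c1 | intermediate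
23 | protected trimer (top 4β→6 middle 4β→8 bottom) | O=C(O[C@@H]1[C@@H](c2c(OCc4ccccc4)c(Br)c3c(c2OCc2ccccc2)[C@H](c2c(OCc6ccc(OCc7ccccc7)c(OCc7ccccc7)c6)cc(OCc6ccc(OCc7ccccc7)c(OCc7ccccc7)c6)c5c2O[C@H](c2ccc(OCc6ccccc6)c(OCc6ccccc6)c2)[C@@H](O)C5)[C@@H](OC(=O)c2cc(OCc4ccccc4)c(OCc4ccccc4)c(OCc4ccccc4)c2)[C@@H](c2ccc(OCc4ccccc4)c(OCc4ccccc4)c2)O3)c2c(OCc3ccccc3)c(Br)c(OCc3ccccc3)c(Br)c2O[C@@H]1c1ccc(OCc2ccccc2)c(OCc2ccccc2)c1)c1cc(OCc2ccccc2)c(OCc2ccccc2)c(OCc2ccccc2)c1 | intermediate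
24 | target | O=C(O[C@@H]1[C@@H](c2c(O)cc3c(c2O)[C@H](c2c(O)cc(O)c4c2O[C@H](c2ccc(O)c(O)c2)[C@@H](O)C4)[C@@H](OC(=O)c2cc(O)c(O)c(O)c2)[C@@H](c2ccc(O)c(O)c2)O3)c2c(O)cc(O)cc2O[C@@H]1c1ccc(O)c(O)c1)c1cc(O)c(O)c(O)c1 | target

**Count and risks**

Total steps: 15. Longest linear sequence: 8 steps (1–6, 14, 15; the epicatechin line 7–10, 12, 13, 14, 15 is equally long).

Steps most likely to fail:

1. Step 6. The bridged ion may be captured at the wrong carbon (return to the five-membered ring), or the mesylate may fragment across C2–C3 instead of ionising with aryl assistance.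

2. Step 13. The thioether of 21 may ionise or be alkylated at sulfur under the Lewis acid (scrambling of the leaving group), and the bromine-deactivated, doubly flanked C6 may attack too slowly. The fallback removes sulfur from this coupling and introduces the leaving group afterwards. It sets out from 16, which would be esterified with 18 (DCC, DMAP) to the gallate F1. F1 and donor 20 (BF3·OEt2, CH2Cl2, −78 °C) should give the (4β→6) dimer F2, which carries no leaving group. DDQ and 2-ethoxyethanol should then oxidise the only benzylic CH2, C4 of the lower unit, to the 4β-(2-ethoxyethoxy) dimer F3; the hindered methine C4–H of the dibrominated top unit should be left. F3 and 13 with TMSOTf in CH2Cl2 at −78 °C would give the protected trimer. The fallback comes back to the route at compound 23.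

3. Step 14. Silver may fail to ionise the hindered aryl thioether of the dimer, the acid set free may strip the DBB ethers, or the free 3-OH of 13 may be alkylated instead of C8. The fallback reverses the order of the two couplings and uses only oxygen leaving groups. It sets out from 19 and 13, which with TMSOTf in CH2Cl2 at −78 °C should give the (4β→8) dimer F4. NBS would brominate the most electron-rich free position, C6 of the catechin unit, to give F5, leaving C6 of the epicatechin unit as the only nucleophilic site. Donor 20, which cannot self-condense and can be used in excess, would then be coupled there (BF3·OEt2, −78 → −30 °C) to give the tetrabromo trimer F6. Hydrogenolysis under the conditions of step 15 removes the extra bromine as well. The fallback comes back to the route at compound 24.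

**Further compounds**

F1 | step 13 | 8-bromo-5,7,3',4'-tetra-O-benzyl-(−)-epicatechin 3-O-[3,4,5-tris(benzyloxy)benzoate] | O=C(O[C@@H]1Cc2c(OCc3ccccc3)cc(OCc3ccccc3)c(Br)c2O[C@@H]1c1ccc(OCc2ccccc2)c(OCc2ccccc2)c1)c1cc(OCc2ccccc2)c(OCc2ccccc2)c(OCc2ccccc2)c1
F2 | step 13 | (4β→6)-linked dimer of 20 and F1 with CH2 at C4 of the lower unit | O=C(O[C@@H]1[C@@H](c2c(OCc4ccccc4)c(Br)c3c(c2OCc2ccccc2)C[C@@H](OC(=O)c2cc(OCc4ccccc4)c(OCc4ccccc4)c(OCc4ccccc4)c2)[C@@H](c2ccc(OCc4ccccc4)c(OCc4ccccc4)c2)O3)c2c(OCc3ccccc3)c(Br)c(OCc3ccccc3)c(Br)c2O[C@@H]1c1ccc(OCc2ccccc2)c(OCc2ccccc2)c1)c1cc(OCc2ccccc2)c(OCc2ccccc2)c(OCc2ccccc2)c1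
F3 | step 13 | F2 with a 4β-(2-ethoxyethoxy) group on the lower unit | O=C(O[C@@H]1[C@@H](c2c(OCc4ccccc4)c(Br)c3c(c2OCc2ccccc2)[C@H](OCCOCC)[C@@H](OC(=O)c2cc(OCc4ccccc4)c(OCc4ccccc4)c(OCc4ccccc4)c2)[C@@H](c2ccc(OCc4ccccc4)c(OCc4ccccc4)c2)O3)c2c(OCc3ccccc3)c(Br)c(OCc3ccccc3)c(Br)c2O[C@@H]1c1ccc(OCc2ccccc2)c(OCc2ccccc2)c1)c1cc(OCc2ccccc2)c(OCc2ccccc2)c(OCc2ccccc2)c1
F4 | step 14 | [8-bromo-tetra-O-benzyl-3-O-(tri-O-benzylgalloyl)epicatechin]-(4β→8)-[3',4'-di-O-benzyl-5,7-di-O-DBB-catechin] | O=C(O[C@@H]1[C@@H](c2c(OCc4ccc(OCc5ccccc5)c(OCc5ccccc5)c4)cc(OCc4ccc(OCc5ccccc5)c(OCc5ccccc5)c4)c3c2O[C@H](c2ccc(OCc4ccccc4)c(OCc4ccccc4)c2)[C@@H](O)C3)c2c(OCc3ccccc3)cc(OCc3ccccc3)c(Br)c2O[C@@H]1c1ccc(OCc2ccccc2)c(OCc2ccccc2)c1)c1cc(OCc2ccccc2)c(OCc2ccccc2)c(OCc2ccccc2)c1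
F5 | step 14 | F4 brominated at C6 of the catechin unit | O=C(O[C@@H]1[C@@H](c2c(OCc4ccc(OCc5ccccc5)c(OCc5ccccc5)c4)c(Br)c(OCc4ccc(OCc5ccccc5)c(OCc5ccccc5)c4)c3c2O[C@H](c2ccc(OCc4ccccc4)c(OCc4ccccc4)c2)[C@@H](O)C3)c2c(OCc3ccccc3)cc(OCc3ccccc3)c(Br)c2O[C@@H]1c1ccc(OCc2ccccc2)c(OCc2ccccc2)c1)c1cc(OCc2ccccc2)c(OCc2ccccc2)c(OCc2ccccc2)c1
F6 | step 14 | protected trimer 23 with an additional bromine at C6 of the catechin unit | O=C(O[C@@H]1[C@@H](c2c(OCc4ccccc4)c(Br)c3c(c2OCc2ccccc2)[C@H](c2c(OCc6ccc(OCc7ccccc7)c(OCc7ccccc7)c6)c(Br)c(OCc6ccc(OCc7ccccc7)c(OCc7ccccc7)c6)c5c2O[C@H](c2ccc(OCc6ccccc6)c(OCc6ccccc6)c2)[C@@H](O)C5)[C@@H](OC(=O)c2cc(OCc4ccccc4)c(OCc4ccccc4)c(OCc4ccccc4)c2)[C@@H](c2ccc(OCc4ccccc4)c(OCc4ccccc4)c2)O3)c2c(OCc3ccccc3)c(Br)c(OCc3ccccc3)c(Br)c2O[C@@H]1c1ccc(OCc2ccccc2)c(OCc2ccccc2)c1)c1cc(OCc2ccccc2)c(OCc2ccccc2)c(OCc2ccccc2)c1
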